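## Retrosynthetic overview

1. Target ⇐ catalyst-controlled epoxidation of the Δ10 prenyl alkene ⇐ cross-metathesis (allyl → prenyl) ⇐ double angeloylation ⇐ asymmetric allylboration of a C8 enal ⇐ allylic oxidation of the isopropenyl methyl.
2. Ring: 4α-Cl/3β-OH ⇐ trans-diaxial HCl opening of a 3β,4β-epoxide; 2β-OH ⇐ Luche reduction; 1β-OAc ⇐ invertive 1,2-acetoxy shift of a 1α,2α-acetoxy-oxirane.
3. Both ring oxiranes (1α,2α and 3β,4β) are made in one Shi epoxidation of the kinetic 2-acetoxy-1,3-diene of (S)-carvone.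
4. Ring order: cyclohexane from (S)-carvone; the two ring oxiranes together (step 2; one is relayed into C1-OAc, the other into Cl/OH); the side-chain oxirane last.

Convention: bisabolane numbering throughout (C6 = ring CH carrying the side chain, then C1, C2, C3 (bears CH3-15), C4, C5; C7 = side-chain sp2 carbon, C14 = its CH2, C8–C13 the chain); β = ring face of the C6–C7 bond; both Shi ketones, (S)-TRIP and Grubbs II are bought catalysts.

## Route

Step 1
Reactants: 1 (S)-(+)-carvone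
Product: 3 (3S)-6-methyl-3-(prop-1-en-2-yl)cyclohexa-1,5-dien-1-yl acetate (2-acetoxy-Δ1,Δ3-diene), via lithium dienolate 2 (not isolated)
Conditions: LDA (1.1 equiv), THF, −78 °C; then Ac2O, −78 → 0 °C
Reagents that add atoms: acetic anhydride, CC(=O)OC(C)=O
Why: Kinetic α′-deprotonation at C1 and O-acylation of the lithium enolate give the cross-conjugated enol acetate (enolate trapping); C6 is untouched.

Step 2
Reactants: 3 (3S)-6-methyl-3-(prop-1-en-2-yl)cyclohexa-1,5-dien-1-yl acetate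
Product: 4 2β-acetoxy-1α,2α:3β,4β-diepoxy-3-methyl-6β-(prop-1-en-2-yl)cyclohexane (anti-bis-epoxide)
Conditions: Shi ketone (D-fructose-derived, 0.4 equiv), Oxone, K2CO3, n-Bu4NHSO4, MeCN/DMM, aq. Na2B4O7–EDTA (pH ≈ 10.5), −10 → 0 °C
Reagents that add atoms: Oxone (potassium peroxymonosulfate), [K+].[O-]S(=O)(=O)OO
Why: Double Shi asymmetric epoxidation (spiro dioxirane transition state) of an enol ester and a conjugated trisubstituted alkene. The D-ketone puts oxygen on the α face of C1=C2 (also anti to the C6 substituent) and on the β face of C3=C4 (also anti to the first oxirane), so catalyst and substrate agree at both sites; the 1,1-disubstituted isopropenyl group reacts much more slowly.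

Step 3
Reactants: 4 2β-acetoxy-1α,2α:3β,4β-diepoxy-3-methyl-6β-(prop-1-en-2-yl)cyclohexane
Product: 5 1β-acetoxy-3β,4β-epoxy-3-methyl-6β-(prop-1-en-2-yl)cyclohexan-2-one
Conditions: PhMe, 120 °C (sealed tube)
Reagents that add atoms: none
Why: Thermal enol ester epoxide → α-acyloxy ketone rearrangement (concerted 1,2-acyloxy shift). The β-acetate carbonyl oxygen attacks C1 anti to the α C1–O bond, so C1 is inverted to 1β-OAc (cis to the C6 substituent) and the oxirane oxygen becomes the C2 ketone.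

Step 4
Reactants: 5 1β-acetoxy-3β,4β-epoxy-3-methyl-6β-(prop-1-en-2-yl)cyclohexan-2-one
Product: 6 1β-acetoxy-3β,4β-epoxy-3-methyl-6β-(prop-1-en-2-yl)cyclohexan-2β-ol
Conditions: NaBH4, CeCl3·7H2O, MeOH, −78 °C
Reagents that add atoms: none
Why: Luche reduction; hydride adds to C2 from the α face, anti to both the β-oxirane oxygen and the axial 1β-OAc, giving the 2β-alcohol (cis-epoxy alcohol); low temperature limits acetyl migration.

Step 5
Reactants: 6 1β-acetoxy-3β,4β-epoxy-3-methyl-6β-(prop-1-en-2-yl)cyclohexan-2β-ol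
Product: 7 (1S,2S,3S,4S,6R)-1-acetoxy-4-chloro-3-methyl-6-(prop-1-en-2-yl)cyclohexane-2,3-diol (4α-Cl and 3β-OH)
Conditions: HCl (1 M in Et2O, 1.1 equiv), CH2Cl2, −40 → 0 °C
Reagents that add atoms: hydrogen chloride, Cl
Why: Fürst–Plattner trans-diaxial epoxide opening. Chloride attacks secondary C4 from the α face with inversion (the mode that opens trans-limonene oxide at C2); tertiary C3 is hindered and deactivated by the adjacent C2–OH, so 4α-Cl/3β-OH result.

Step 6
Reactants: 7 (1S,2S,3S,4S,6R)-1-acetoxy-4-chloro-3-methyl-6-(prop-1-en-2-yl)cyclohexane-2,3-diol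
Product: 9 2-[(1R,2S,3S,4S,5S)-2-acetoxy-5-chloro-3,4-dihydroxy-4-methylcyclohexyl]prop-2-enal (C8 enal), via allylic alcohol 8 (not isolated)
Conditions: SeO2 (0.5 equiv), t-BuOOH, CH2Cl2, rt; then TEMPO (10 mol%), PhI(OAc)2, CH2Cl2, rt
Reagents that add atoms: selenium dioxide (catalytic oxygen carrier), O=[Se]=O; tert-butyl hydroperoxide (terminal oxygen source), CC(C)(C)OO
Why: Riley–Sharpless allylic oxidation (ene, then [2,3]-shift) at the isopropenyl methyl; C6–H is deactivated by the neighbouring CH–OAc. TEMPO/PhI(OAc)2 then oxidises only the primary allylic alcohol. No stereocentre is formed.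

Step 7
Reactants: 9 2-[(1R,2S,3S,4S,5S)-2-acetoxy-5-chloro-3,4-dihydroxy-4-methylcyclohexyl]prop-2-enal
Product: 11 (1S,2S,3S,4S,6R)-1-acetoxy-4-chloro-6-[(3S)-3-hydroxyhexa-1,5-dien-2-yl]-3-methylcyclohexane-2,3-diol, via pinacol borate 10 (not isolated)
Conditions: allyl-B(pin) (1.5 equiv), (S)-TRIP (5 mol%), PhMe, −30 °C; then aq. NH4Cl
Reagents that add atoms: allylboronic acid pinacol ester, C=CCB1OC(C)(C)C(C)(C)O1
Why: Chiral phosphoric acid-catalysed allylboration through a chair Zimmerman–Traxler transition state. The (S)-catalyst delivers allyl to the Si face of the aldehyde (as PhCHO → (S)-carbinol), setting C8 as S under catalyst control; the boronate tolerates the free hydroxyls.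

Step 8
Reactants: 11 (1S,2S,3S,4S,6R)-1-acetoxy-4-chloro-6-[(3S)-3-hydroxyhexa-1,5-dien-2-yl]-3-methylcyclohexane-2,3-diol
Product: 12 (8S)-1β-acetoxy-2β,8-bis(angeloyloxy)-4α-chloro-3β-hydroxy-12,13-dinorbisabola-7(14),10-diene
Conditions: angelic acid (3 equiv), 2,4,6-trichlorobenzoyl chloride, Et3N, PhMe, rt; then 11, PhMe, 75 °C (no DMAP)
Reagents that add atoms: angelic acid [(Z)-2-methylbut-2-enoic acid], C/C=C(/C)C(=O)O
Why: Yamaguchi-type esterification through the mixed anhydride. Omitting DMAP suppresses Z → E isomerisation to tiglate; both secondary hydroxyls (C2, C8) are acylated and the tertiary 3-OH is inert.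

Step 9
Reactants: 12 (8S)-1β-acetoxy-2β,8-bis(angeloyloxy)-4α-chloro-3β-hydroxy-12,13-dinorbisabola-7(14),10-diene
Product: 13 (8S)-1β-acetoxy-2β,8-bis(angeloyloxy)-4α-chloro-3β-hydroxybisabola-7(14),10-diene
Conditions: Grubbs II (5 mol%), 2-methyl-2-butene/CH2Cl2, 40 °C
Reagents that add atoms: 2-methyl-2-butene, CC=C(C)C
Why: Olefin cross-metathesis of the terminal alkene with 2-methyl-2-butene installs the prenyl terminus; the hindered 1,1-disubstituted C7=C14 alkene and the conjugated angelates do not take part.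

Step 10
Reactants: 13 (8S)-1β-acetoxy-2β,8-bis(angeloyloxy)-4α-chloro-3β-hydroxybisabola-7(14),10-diene
Product: 14 (1S,2S,3S,4S,6R,8S,10S)-1-acetoxy-2,8-bis(angeloyloxy)-4-chloro-10,11-epoxy-3-hydroxybisabol-7(14)-ene (CNP0313121.1)
Conditions: ent-Shi ketone (L-fructose-derived, 0.3 equiv), Oxone, K2CO3 (pH ≈ 10), n-Bu4NHSO4, MeCN/DMM/H2O, 0 °C
Reagents that add atoms: Oxone (potassium peroxymonosulfate), [K+].[O-]S(=O)(=O)OO
Why: Shi asymmetric epoxidation of the only electron-rich trisubstituted alkene. The L-ketone gives the (10S)-2,2-dimethyloxirane by catalyst control; the allylic-ester exo-methylene and the angelates are far slower, and pH ≈ 10 at 0 °C is too mild to close the trans-diaxial chlorohydrin.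

## Compound list

1 | (S)-(+)-carvone | C=C(C)[C@H]1CC=C(C)C(=O)C1 | starting material
2 | lithium (3S)-6-methyl-3-(prop-1-en-2-yl)cyclohexa-1,5-dien-1-olate (kinetic dienolate) | C=C(C)[C@H]1CC=C(C)C(O[Li])=C1 | intermediate (not isolated)
3 | (3S)-6-methyl-3-(prop-1-en-2-yl)cyclohexa-1,5-dien-1-yl acetate | C=C(C)[C@H]1CC=C(C)C(OC(C)=O)=C1 | intermediate
4 | 2β-acetoxy-1α,2α:3β,4β-diepoxy-3-methyl-6β-(prop-1-en-2-yl)cyclohexane | C=C(C)[C@H]1C[C@H]2O[C@@]2(C)[C@]3(OC(C)=O)O[C@H]13 | intermediate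
5 | 1β-acetoxy-3β,4β-epoxy-3-methyl-6β-(prop-1-en-2-yl)cyclohexan-2-one | C=C(C)[C@H]1C[C@H]2O[C@@]2(C)C(=O)[C@H]1OC(C)=O | intermediate
6 | 1β-acetoxy-3β,4β-epoxy-3-methyl-6β-(prop-1-en-2-yl)cyclohexan-2β-ol | C=C(C)[C@H]1C[C@H]2O[C@@]2(C)[C@@H](O)[C@H]1OC(C)=O | intermediate
7 | (1S,2S,3S,4S,6R)-1-acetoxy-4-chloro-3-methyl-6-(prop-1-en-2-yl)cyclohexane-2,3-diol | C=C(C)[C@H]1C[C@H](Cl)[C@@](C)(O)[C@@H](O)[C@H]1OC(C)=O | intermediate
8 | C8 allylic alcohol of 7 (6-(3-hydroxyprop-1-en-2-yl) analogue) | C=C(CO)[C@H]1C[C@H](Cl)[C@@](C)(O)[C@@H](O)[C@H]1OC(C)=O | intermediate (not isolated)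
9 | 2-[(1R,2S,3S,4S,5S)-2-acetoxy-5-chloro-3,4-dihydroxy-4-methylcyclohexyl]prop-2-enal | C=C(C=O)[C@H]1C[C@H](Cl)[C@@](C)(O)[C@@H](O)[C@H]1OC(C)=O | intermediate
10 | 8-O-(pinacolatoboryl) ether of 11 | C=C([C@H](CC=C)OB2OC(C)(C)C(C)(C)O2)[C@H]1C[C@H](Cl)[C@@](C)(O)[C@@H](O)[C@H]1OC(C)=O | intermediate (not isolated)
11 | (1S,2S,3S,4S,6R)-1-acetoxy-4-chloro-6-[(3S)-3-hydroxyhexa-1,5-dien-2-yl]-3-methylcyclohexane-2,3-diol | C=C([C@H](CC=C)O)[C@H]1C[C@H](Cl)[C@@](C)(O)[C@@H](O)[C@H]1OC(C)=O | intermediate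
12 | (8S)-1β-acetoxy-2β,8-bis(angeloyloxy)-4α-chloro-3β-hydroxy-12,13-dinorbisabola-7(14),10-diene | C=C([C@H](CC=C)OC(=O)/C(C)=C\C)[C@H]1C[C@H](Cl)[C@@](C)(O)[C@@H](OC(=O)/C(C)=C\C)[C@H]1OC(C)=O | intermediate
13 | (8S)-1β-acetoxy-2β,8-bis(angeloyloxy)-4α-chloro-3β-hydroxybisabola-7(14),10-diene | C=C([C@H](CC=C(C)C)OC(=O)/C(C)=C\C)[C@H]1C[C@H](Cl)[C@@](C)(O)[C@@H](OC(=O)/C(C)=C\C)[C@H]1OC(C)=O | intermediate
14 | (1S,2S,3S,4S,6R,8S,10S)-1-acetoxy-2,8-bis(angeloyloxy)-4-chloro-10,11-epoxy-3-hydroxybisabol-7(14)-ene | C=C([C@H](C[C@@H]1OC1(C)C)OC(=O)/C(C)=C\C)[C@H]1C[C@H](Cl)[C@@](C)(O)[C@@H](OC(=O)/C(C)=C\C)[C@H]1OC(C)=O | target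

## Step count and risks

Total step count: 10. Longest linear sequence: 10 steps from (S)-carvone.

Three steps most likely to fail:

**Step 2 (double Shi epoxidation).** The acetoxy-oxirane may hydrolyse at pH 10.5, and the isopropenyl group may be over-oxidised. The fallback sets out from 1 and comes back at 6. The kinetic enolate of 1 (LDA, THF, −78 °C) is hydroxylated with 2-(phenylsulfonyl)-3-phenyloxaziridine anti to the C6 substituent, giving 1α-hydroxy-3-methyl-6β-(prop-1-en-2-yl)cyclohex-3-en-2-one F1. Mitsunobu inversion (AcOH, PPh3, DIAD) gives the 1β-acetoxy enone F2. Luche reduction gives the 1β-acetoxy-2β-hydroxy allylic alcohol F3. Hydroxyl-directed epoxidation (VO(acac)2, t-BuOOH) of F3 then delivers 6.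

**Step 3 (thermal invertive acetoxy shift).** The bis-epoxide may decompose before it rearranges. The fallback sets out from 4 and comes back at 5. Brief methanolysis (K2CO3, MeOH, −20 °C) removes the acetyl group; the hemiketal collapses with retention to 1α-hydroxy-3β,4β-epoxy-3-methyl-6β-(prop-1-en-2-yl)cyclohexan-2-one F4. Mitsunobu reaction of F4 with AcOH (PPh3, DIAD) inverts C1 and gives 5.

**Step 8 (double angeloylation).** The C2–OH is hindered, angelate can isomerise to tiglate, and the C1 acetate can migrate to O-2. The fallback sets out from 11 and comes back at 12. Both secondary hydroxyls are esterified with 2-[bis(2,2,2-trifluoroethoxy)phosphoryl]propanoic acid (DCC, CH2Cl2, no DMAP) to give the 2,8-bis(phosphonopropanoate) F5. A double Still–Gennari olefination of F5 (KHMDS, 18-crown-6, THF, −78 °C, then acetaldehyde) builds both (Z)-2-methylbut-2-enoates on the molecule and gives 12.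

## Further compounds

F1 | step 2 | 1α-hydroxy-3-methyl-6β-(prop-1-en-2-yl)cyclohex-3-en-2-one (trans-6-hydroxycarvone) | C=C(C)[C@H]1CC=C(C)C(=O)[C@@H]1O
F2 | step 2 | 1β-acetoxy-3-methyl-6β-(prop-1-en-2-yl)cyclohex-3-en-2-one (cis-6-acetoxycarvone) | C=C(C)[C@H]1CC=C(C)C(=O)[C@H]1OC(C)=O
F3 | step 2 | 1β-acetoxy-3-methyl-6β-(prop-1-en-2-yl)cyclohex-3-en-2β-ol | C=C(C)[C@H]1CC=C(C)[C@@H](O)[C@H]1OC(C)=O
F4 | step 3 | 1α-hydroxy-3β,4β-epoxy-3-methyl-6β-(prop-1-en-2-yl)cyclohexan-2-one | C=C(C)[C@H]1C[C@H]2O[C@@]2(C)C(=O)[C@@H]1O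
F5 | step 8 | 2,8-bis{2-[bis(2,2,2-trifluoroethoxy)phosphoryl]propanoate} of 11 | C=C([C@H](CC=C)OC(=O)C(C)P(=O)(OCC(F)(F)F)OCC(F)(F)F)[C@H]1C[C@H](Cl)[C@@](C)(O)[C@@H](OC(=O)C(C)P(=O)(OCC(F)(F)F)OCC(F)(F)F)[C@H]1OC(C)=O
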